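**Retrosynthetic overview**
- Last C–C bond: the single bond between the two E-olefins of the diene, by Pd-catalysed coupling of an E-alkenylalane (Zr-catalysed methylalumination of a cyclohexenyl butyne, which fixes the trisubstituted olefin) with an (R)-configured chromanyl vinyl iodide; desilylation ends the route.
- Chroman ring (second ring, separate branch): Sharpless epoxidation of a geraniol-type E-allylic alcohol, then 6-exo opening of the epoxide by the phenol with inversion sets the only stereocentre; glycol cleavage and Takai olefination give the vinyl iodide.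
- Cyclohexene ring (first ring): a one-flask Robinson annulation (Michael addition, aldol condensation, decarboxylation) of ethyl acetoacetate with an alkynyl vinyl ketone forms the ring CH2–CH2 bond next to the methyl-bearing olefin carbon and the tetrasubstituted C=C; C=O is then turned into CMe2 (MeLi, then Me2TiCl2).
- Enabling feature: in the cyclohexene ring, the olefin carbon that carries the ring methyl, that methyl and the adjacent ring CH2 form an acetone unit. The CMe2 carbon on the other side of the chain-bearing olefin carbon is a masked ketone: without one methyl it is a terminus of a symmetrical 1,3-dimethyl-2-alkylcyclohexenyl cation, so a 3-methyl-2-alkylcyclohex-2-enone is the ring in latent form and methylation at either cation terminus gives the same compound.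

Key step: step 3

Remark: read from the SMILES, the chroman stereocentre is (R) (priority O > sp2 side-chain carbon > ring CH2 > CH3); natural L-(+)-tartrate in step 10 is chosen for this enantiomer.

**Step 1**
Reactants: 1 hex-5-ynoic acid
Product: 3 N-methoxy-N-methylhex-5-ynamide, via acyl imidazole 2 (not isolated)
Conditions: CDI, CH2Cl2, rt; then MeNH(OMe)·HCl, rt
Reagents that add atoms: N,O-dimethylhydroxylamine hydrochloride, CNOC.Cl
Why: CDI activates the acid as its acyl imidazole, which the hydroxylamine converts into the Weinreb amide (standard amide formation), and the terminal alkyne is inert.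

**Step 2**
Reactants: 3 N-methoxy-N-methylhex-5-ynamide
Product: 4 oct-1-en-7-yn-3-one
Conditions: CH2=CHMgBr (2.2 equiv), THF, −20 to 0 °C; then cold 1 M HCl
Reagents that add atoms: vinylmagnesium bromide, C=C[Mg]Br
Why: Addition of the vinyl Grignard reagent to the Weinreb amide stops at the chelated tetrahedral adduct, so acidic work-up should release the vinyl ketone without over-addition (Weinreb ketone synthesis); the second equivalent only deprotonates the alkyne, and the enone is used at once to avoid polymerisation.

**Step 3**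
Reactants: 4 oct-1-en-7-yn-3-one, 5 ethyl acetoacetate
Product: 8 2-(but-3-yn-1-yl)-3-methylcyclohex-2-en-1-one, via Michael adduct 6 (not isolated), via annulated keto ester 7 (not isolated)
Conditions: NaOEt (0.1 equiv), EtOH, 0 °C to rt; then KOH, H2O/EtOH, reflux; then HCl (pH 2)
Reagents that add atoms: none
Why: Catalytic ethoxide generates the acetoacetate carbanion, which adds to the terminal CH2 of vinyl ketone 4 (Michael addition) and so forms the ring CH2–CH2 bond next to the future methyl-bearing olefin carbon; the ketone enolate on the chain side of 6 then attacks the acetyl carbonyl, E1cB loss of water forms the tetrasubstituted ring C=C, and hydroxide saponifies the ester of 7, whose vinylogous β-keto acid loses CO2, so the activating ester is removed in the same flask. The closest known reaction type is the Robinson annulation of β-keto esters with alkyl vinyl ketones, which gives 2-alkyl-3-methylcyclohex-2-enones after decarboxylation. The cyclohexene ring closes by a 6-(enolendo)-exo-trig aldol addition. No stereocentre is formed. The step needs regioselectivity in the aldol stage (the chain CH2 must attack the acetyl C=O, and the acetyl CH3 must not attack the chain ketone): the aldol additions are reversible, dehydration is not, and the conjugated tetrasubstituted enone is the thermodynamic sink. It also needs chemoselectivity towards the terminal alkyne, which is inert to alkoxide and to aqueous hydroxide at reflux.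

**Step 4**
Reactants: 8 2-(but-3-yn-1-yl)-3-methylcyclohex-2-en-1-one
Product: 9 2-(but-3-yn-1-yl)-1,3-dimethylcyclohex-2-en-1-ol (racemic)
Conditions: MeLi (2.5 equiv), Et2O, −78 to 0 °C; then H2O
Reagents that add atoms: methyllithium, C[Li]
Why: After one equivalent has deprotonated the alkyne, methyllithium should add 1,2 to the hindered β,β-disubstituted enone (carbonyl addition of a hard nucleophile) to give the racemic tertiary allylic alcohol, whose stereocentre is erased in the next step.

**Step 5**
Reactants: 9 2-(but-3-yn-1-yl)-1,3-dimethylcyclohex-2-en-1-ol (racemic)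
Product: 10 2-(but-3-yn-1-yl)-1,3,3-trimethylcyclohex-1-ene
Conditions: Me2Zn, TiCl4, CH2Cl2, −40 °C (gives Me2TiCl2); then 9, −40 to 0 °C
Reagents that add atoms: dimethyltitanium dichloride, C[Ti](C)(Cl)Cl (made in the flask from dimethylzinc, C[Zn]C, and TiCl4)
Why: Reetz-type SN1 methylation of a tertiary alcohol, in which the titanium alkoxide ionises to the 1,3-dimethyl-2-alkylcyclohexenyl cation and methyl transfer from titanium within the ion pair builds the quaternary CMe2 carbon; both termini of the symmetrical allyl cation give the same tetrasubstituted olefin, so no regiochemical issue arises.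

**Step 6**
Reactants: 11 2,5-dihydroxybenzaldehyde
Product: 12 5-[(tert-butyldimethylsilyl)oxy]-2-hydroxybenzaldehyde
Conditions: TBSCl (1.05 equiv), imidazole, CH2Cl2, 0 °C
Reagents that add atoms: tert-butyldimethylsilyl chloride, CC(C)(C)[Si](C)(C)Cl
Why: The 5-OH should be silylated selectively because the 2-OH is deactivated by its hydrogen bond to the aldehyde (selective silyl ether formation).

**Step 7**
Reactants: 12 5-[(tert-butyldimethylsilyl)oxy]-2-hydroxybenzaldehyde
Product: 13 4-[(tert-butyldimethylsilyl)oxy]-2-(1-hydroxybut-3-yn-1-yl)phenol (racemic)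
Conditions: propargyl bromide, Zn dust, THF/sat. aq NH4Cl, 0 °C to rt
Reagents that add atoms: propargyl bromide, C#CCBr
Why: Zinc-mediated Barbier propargylation in aqueous medium adds the allenylzinc species through its γ-carbon to give the homopropargylic alcohol and tolerates the free phenol; the new carbinol centre is racemic and is removed in step 8.

**Step 8**
Reactants: 13 4-[(tert-butyldimethylsilyl)oxy]-2-(1-hydroxybut-3-yn-1-yl)phenol (racemic)
Product: 14 2-(but-3-yn-1-yl)-4-[(tert-butyldimethylsilyl)oxy]phenol
Conditions: Et3SiH, TFA, CH2Cl2, −10 to 0 °C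
Reagents that add atoms: none
Why: Ionic hydrogenation, in which TFA ionises the ortho-hydroxybenzylic alcohol to an ortho-quinone methide that Et3SiH reduces to the benzylic CH2, while the aryl silyl ether and the alkyne should stay untouched.

**Step 9**
Reactants: 14 2-(but-3-yn-1-yl)-4-[(tert-butyldimethylsilyl)oxy]phenol
Product: 16 (2E)-5-{5-[(tert-butyldimethylsilyl)oxy]-2-hydroxyphenyl}-3-methylpent-2-en-1-ol, via E-alkenylalane 15 (not isolated)
Conditions: Me3Al (3.5 equiv), Cp2ZrCl2 (0.3 equiv), (CH2Cl)2, 0 °C to rt; then n-BuLi, (CH2O)n, THF, −30 °C to rt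
Reagents that add atoms: trimethylaluminium, C[Al](C)C; paraformaldehyde (formaldehyde), C=O
Why: Negishi zirconium-catalysed carboalumination adds methyl and aluminium syn across the terminal alkyne with methyl on the internal carbon, and the derived alanate is hydroxymethylated with retention, which fixes the E-trisubstituted olefin; the phenol is carried as its aluminium phenoxide.

**Step 10**
Reactants: 16 (2E)-5-{5-[(tert-butyldimethylsilyl)oxy]-2-hydroxyphenyl}-3-methylpent-2-en-1-ol
Product: 18 (1S)-1-[(2R)-6-[(tert-butyldimethylsilyl)oxy]-2-methyl-3,4-dihydro-2H-chromen-2-yl]ethane-1,2-diol, via epoxy alcohol 17 (not isolated)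
Conditions: Ti(OiPr)4 (1.2 equiv), L-(+)-diethyl tartrate (1.4 equiv), t-BuOOH, 4 Å MS, CH2Cl2, −25 °C; aqueous tartaric acid work-up; then CSA (0.1 equiv), CH2Cl2, 0 °C
Reagents that add atoms: tert-butyl hydroperoxide, CC(C)(C)OO
Why: Katsuki–Sharpless asymmetric epoxidation of this geraniol-type E-allylic alcohol with L-(+)-tartrate should give the (2S,3S)-epoxy alcohol, and acid-catalysed 6-exo opening by the phenol at the tertiary epoxide carbon with inversion then sets the (R)-configured quaternary chroman carbon.

**Step 11**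
Reactants: 18 (1S)-1-[(2R)-6-[(tert-butyldimethylsilyl)oxy]-2-methyl-3,4-dihydro-2H-chromen-2-yl]ethane-1,2-diol
Product: 19 (2R)-6-[(tert-butyldimethylsilyl)oxy]-2-methyl-3,4-dihydro-2H-chromene-2-carbaldehyde
Conditions: NaIO4, THF/pH 7 buffer, 0 °C to rt
Reagents that add atoms: none
Why: Periodate cleaves the 1,2-diol to the aldehyde (Malaprade glycol cleavage); the stereocentre has no α-hydrogen and cannot epimerise, and the silyl ether protects the phenol against periodate oxidation.

**Step 12**
Reactants: 19 (2R)-6-[(tert-butyldimethylsilyl)oxy]-2-methyl-3,4-dihydro-2H-chromene-2-carbaldehyde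
Product: 20 tert-butyl({(2R)-2-[(E)-2-iodoethenyl]-2-methyl-3,4-dihydro-2H-chromen-6-yl}oxy)dimethylsilane
Conditions: CrCl2 (6 equiv), CHI3 (2 equiv), THF, 0 °C to rt
Reagents that add atoms: iodoform, IC(I)I
Why: Takai olefination, in which the geminal dichromium species from CrCl2 and CHI3 adds to the aldehyde and eliminates to the E-vinyl iodide, a selectivity that should be high with this hindered α-quaternary aldehyde.

**Step 13**
Reactants: 10 2-(but-3-yn-1-yl)-1,3,3-trimethylcyclohex-1-ene, 20 tert-butyl({(2R)-2-[(E)-2-iodoethenyl]-2-methyl-3,4-dihydro-2H-chromen-6-yl}oxy)dimethylsilane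
Product: 22 tert-butyldimethyl({(2R)-2-methyl-2-[(1E,3E)-4-methyl-6-(2,6,6-trimethylcyclohex-1-en-1-yl)hexa-1,3-dien-1-yl]-3,4-dihydro-2H-chromen-6-yl}oxy)silane, via E-alkenylalane 21 (not isolated)
Conditions: 10, Me3Al (2 equiv), Cp2ZrCl2 (0.25 equiv), (CH2Cl)2, rt; then 20, ZnCl2, Pd(PPh3)4 (5 mol%), THF, rt
Reagents that add atoms: trimethylaluminium, C[Al](C)C
Why: Syn methylalumination of alkyne 10 (methyl to the internal carbon) gives the E-alkenylalane, which should couple with vinyl iodide 20 with retention at both olefins under Pd(PPh3)4 and ZnCl2 (Negishi alkenyl–alkenyl coupling), so the (E,E)-diene forms stereospecifically; THF tempers the Lewis acidity of the aluminium species towards the allylic aryl ether.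

**Step 14**
Reactants: 22 tert-butyldimethyl({(2R)-2-methyl-2-[(1E,3E)-4-methyl-6-(2,6,6-trimethylcyclohex-1-en-1-yl)hexa-1,3-dien-1-yl]-3,4-dihydro-2H-chromen-6-yl}oxy)silane
Product: 23 (2R)-2-methyl-2-[(1E,3E)-4-methyl-6-(2,6,6-trimethylcyclohex-1-en-1-yl)hexa-1,3-dien-1-yl]-3,4-dihydro-2H-chromen-6-ol
Conditions: TBAF, AcOH, THF, 0 °C, argon
Reagents that add atoms: none
Why: Buffered fluoride should cleave the aryl silyl ether (desilylation) and leave the diene and the tertiary allylic aryl ether untouched.

**Compound list**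
1 | hex-5-ynoic acid | C#CCCCC(=O)O | starting material
2 | 1-(hex-5-ynoyl)imidazole | C#CCCCC(=O)n1ccnc1 | intermediate (not isolated)
3 | N-methoxy-N-methylhex-5-ynamide | C#CCCCC(=O)N(C)OC | intermediate
4 | oct-1-en-7-yn-3-one | C=CC(=O)CCCC#C | intermediate
5 | ethyl acetoacetate | CCOC(=O)CC(C)=O | starting material
6 | ethyl 2-acetyl-5-oxodec-9-ynoate | CCOC(=O)C(CCC(=O)CCCC#C)C(C)=O | intermediate (not isolated)
7 | ethyl 3-(but-3-yn-1-yl)-2-methyl-4-oxocyclohex-2-ene-1-carboxylate | CCOC(=O)C1CCC(=O)C(CCC#C)=C1C | intermediate (not isolated)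
8 | 2-(but-3-yn-1-yl)-3-methylcyclohex-2-en-1-one | CC1=C(CCC#C)C(=O)CCC1 | intermediate
9 | 2-(but-3-yn-1-yl)-1,3-dimethylcyclohex-2-en-1-ol (racemic) | CC1=C(CCC#C)C(C)(O)CCC1 | intermediate
10 | 2-(but-3-yn-1-yl)-1,3,3-trimethylcyclohex-1-ene | CC1=C(CCC#C)C(C)(C)CCC1 | intermediate
11 | 2,5-dihydroxybenzaldehyde | O=Cc1cc(O)ccc1O | starting material
12 | 5-[(tert-butyldimethylsilyl)oxy]-2-hydroxybenzaldehyde | O=Cc1cc(O[Si](C)(C)C(C)(C)C)ccc1O | intermediate
13 | 4-[(tert-butyldimethylsilyl)oxy]-2-(1-hydroxybut-3-yn-1-yl)phenol (racemic) | C#CCC(O)c1cc(O[Si](C)(C)C(C)(C)C)ccc1O | intermediate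
14 | 2-(but-3-yn-1-yl)-4-[(tert-butyldimethylsilyl)oxy]phenol | C#CCCc1cc(O[Si](C)(C)C(C)(C)C)ccc1O | intermediate
15 | [(1E)-4-{5-[(tert-butyldimethylsilyl)oxy]-2-[(dimethylalumanyl)oxy]phenyl}-2-methylbut-1-en-1-yl]dimethylalane | C[Al](C)/C=C(\C)CCc1cc(O[Si](C)(C)C(C)(C)C)ccc1O[Al](C)C | intermediate (not isolated)
16 | (2E)-5-{5-[(tert-butyldimethylsilyl)oxy]-2-hydroxyphenyl}-3-methylpent-2-en-1-ol | OC/C=C(\C)CCc1cc(O[Si](C)(C)C(C)(C)C)ccc1O | intermediate
17 | [(2S,3S)-3-(2-{5-[(tert-butyldimethylsilyl)oxy]-2-hydroxyphenyl}ethyl)-3-methyloxiran-2-yl]methanol | OC[C@@H]1O[C@@]1(C)CCc2cc(O[Si](C)(C)C(C)(C)C)ccc2O | intermediate (not isolated)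
18 | (1S)-1-[(2R)-6-[(tert-butyldimethylsilyl)oxy]-2-methyl-3,4-dihydro-2H-chromen-2-yl]ethane-1,2-diol | OC[C@H](O)[C@@]1(C)CCc2cc(O[Si](C)(C)C(C)(C)C)ccc2O1 | intermediate
19 | (2R)-6-[(tert-butyldimethylsilyl)oxy]-2-methyl-3,4-dihydro-2H-chromene-2-carbaldehyde | O=C[C@@]1(C)CCc2cc(O[Si](C)(C)C(C)(C)C)ccc2O1 | intermediate
20 | tert-butyl({(2R)-2-[(E)-2-iodoethenyl]-2-methyl-3,4-dihydro-2H-chromen-6-yl}oxy)dimethylsilane | I/C=C/[C@@]1(C)CCc2cc(O[Si](C)(C)C(C)(C)C)ccc2O1 | intermediate
21 | dimethyl[(1E)-2-methyl-4-(2,6,6-trimethylcyclohex-1-en-1-yl)but-1-en-1-yl]alane | C[Al](C)/C=C(\C)CCC1=C(C)CCCC1(C)C | intermediate (not isolated)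
22 | tert-butyldimethyl({(2R)-2-methyl-2-[(1E,3E)-4-methyl-6-(2,6,6-trimethylcyclohex-1-en-1-yl)hexa-1,3-dien-1-yl]-3,4-dihydro-2H-chromen-6-yl}oxy)silane | CC1=C(CC/C(C)=C/C=C/[C@@]2(C)CCc3cc(O[Si](C)(C)C(C)(C)C)ccc3O2)C(C)(C)CCC1 | intermediate
23 | (2R)-2-methyl-2-[(1E,3E)-4-methyl-6-(2,6,6-trimethylcyclohex-1-en-1-yl)hexa-1,3-dien-1-yl]-3,4-dihydro-2H-chromen-6-ol | CC1=C(CC/C(C)=C/C=C/[C@@]2(C)CCc3cc(O)ccc3O2)C(C)(C)CCC1 | target

**Step count**
Total step count: 14 (steps 1–5 for the cyclohexene fragment, steps 6–12 for the chroman fragment, steps 13 and 14 for union and deprotection).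
Longest linear sequence: 9 steps (steps 6–12, then 13 and 14, from 2,5-dihydroxybenzaldehyde).

**Steps most likely to fail**

Step 5. The allyl cation may lose a proton (elimination to a ring diene) or be captured by the pendant alkyne faster than methyl is transferred from titanium. The fallback sets out from enone 8. Conjugate addition of Me2CuLi (excess, THF, −78 to 0 °C) to the β-carbon that already carries the ring methyl, with trapping of the enolate by PhNTf2, should give the enol triflate 2-(but-3-yn-1-yl)-3,3-dimethylcyclohex-1-en-1-yl trifluoromethanesulfonate F1. Coupling of F1 with MeMgBr under Fe(acac)3 catalysis (THF/NMP, 0 °C, one extra equivalent for the alkyne C–H) should give 10, where the fallback comes back to the route. The same compound results because the new methyl enters at the former carbonyl carbon and the CMe2 carbon is the former β-carbon.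

Step 10. The free phenol may sequester the titanium tartrate complex or be oxidised by the hydroperoxide, which would slow the epoxidation and erode its enantioselectivity. The fallback sets out from 16. Chemoselective O-allylation of the phenol (allyl bromide, K2CO3, acetone) should give the allyl ether (2E)-5-{2-(allyloxy)-5-[(tert-butyldimethylsilyl)oxy]phenyl}-3-methylpent-2-en-1-ol F2. Catalytic Katsuki–Sharpless epoxidation of F2 with L-(+)-diethyl tartrate should give the epoxy alcohol [(2S,3S)-3-(2-{2-(allyloxy)-5-[(tert-butyldimethylsilyl)oxy]phenyl}ethyl)-3-methyloxiran-2-yl]methanol F3. Removal of the allyl group with Pd(PPh3)4 and morpholine gives 17, which CSA cyclises to 18, where the fallback comes back to the route.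

Step 13. The aluminium Lewis acids in the one-flask coupling may ionise the tertiary allylic aryl ether, or transmetalation to palladium may stall. The fallback sets out from 10. The same carboalumination, quenched with I2, should give the vinyl iodide 2-[(3E)-4-iodo-3-methylbut-3-en-1-yl]-1,3,3-trimethylcyclohex-1-ene F4. Iodine–lithium exchange with t-BuLi and trapping with 2-isopropoxy-4,4,5,5-tetramethyl-1,3,2-dioxaborolane should give the pinacol boronate 4,4,5,5-tetramethyl-2-[(1E)-2-methyl-4-(2,6,6-trimethylcyclohex-1-en-1-yl)but-1-en-1-yl]-1,3,2-dioxaborolane F5. Suzuki–Miyaura coupling of F5 with 20 (Pd(PPh3)4, aqueous K3PO4, THF) should give 22, where the fallback comes back to the route.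

**Further compounds**
F1 | step 5 | 2-(but-3-yn-1-yl)-3,3-dimethylcyclohex-1-en-1-yl trifluoromethanesulfonate | C#CCCC1=C(OS(=O)(=O)C(F)(F)F)CCCC1(C)C
F2 | step 10 | (2E)-5-{2-(allyloxy)-5-[(tert-butyldimethylsilyl)oxy]phenyl}-3-methylpent-2-en-1-ol | OC/C=C(\C)CCc1cc(O[Si](C)(C)C(C)(C)C)ccc1OCC=C
F3 | step 10 | [(2S,3S)-3-(2-{2-(allyloxy)-5-[(tert-butyldimethylsilyl)oxy]phenyl}ethyl)-3-methyloxiran-2-yl]methanol | OC[C@@H]1O[C@@]1(C)CCc2cc(O[Si](C)(C)C(C)(C)C)ccc2OCC=C
F4 | step 13 | 2-[(3E)-4-iodo-3-methylbut-3-en-1-yl]-1,3,3-trimethylcyclohex-1-ene | I/C=C(\C)CCC1=C(C)CCCC1(C)C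
F5 | step 13 | 4,4,5,5-tetramethyl-2-[(1E)-2-methyl-4-(2,6,6-trimethylcyclohex-1-en-1-yl)but-1-en-1-yl]-1,3,2-dioxaborolane | CC1(C)OB(/C=C(\C)CCC2=C(C)CCCC2(C)C)OC1(C)C
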